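Side product A and target leave the gamma run in a split that has to be carried over to a more dilute flask.

| flask | substrate | coupling partner | remark | time |
|---|---|---|---|---|
| gamma | 1.5 M | 1.1 equiv | run made earlier |  |
| flask | 1.0 M | 1.10 equiv |  | 40 min |

- gamma (time / min: side product A / %, target / %, substrate / %): 0.333: 1.4, 0.1, 90.0; 0.500: 2.6, 0.4, 85.8; 0.833: 4.4, 1.7, 77.9; 1.33: 8.6, 0.6, 68.0; 2.50: 20.3, 3.0, 51.5; 4.00: 31.6, 4.7, 37.7

(standard deviation of a reading: 0.5 percentage points)



- ratio of side product A to target at 40 s
- ratio of side product A to target at 5.0 min
- ratio of side product A to target at 40 min
- which of side product A and target there is more of at 40 min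

In the first instants of the gamma run, at 0.333 min, substrate has lost 10.0%, yet 8.50% of the charge appears in neither product, so material waits in unseen forms. In the middle, that missing share reads 25.2% at 2.50 min and 26.0% at 4.00 min, while both products climb. Those two times, pooled, give a ratio of side product A to target of 6.74, a reading that rests on target values of 3.0% and 4.7% against a scatter of 0.5 percentage points.

The gamma run has a single concentration, so it shows no order, and my reckoning takes an assumption: side product A takes up coupling partner and target does not, which makes the ratio proportional to the partner concentration. Dividing the pooled ratio by the 1.65 M of partner charged in the gamma run gives s = 4.09 L mol⁻¹, a selectivity factor: the ratio per unit of partner concentration charged.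

The new flask charges 1.10 M of partner, so s gives a ratio of 4.49. The gamma ratio reads 6.77 at 2.50 min and 6.72 at 4.00 min, so I hold this number at all three asked times, with side product A ahead. The end of the new flask lies beyond the readings, which stop at 4.00 min.

The forecast, unlike this reckoning, keeps the gamma ratio unscaled: 6.7 at 40 s, 6.7 at 5.0 min and 6.7 at 40 min, with side product A ahead, “with no drift as the partner depletes”.

The new flask gives 4.76, 4.84 and 4.97 at those times, with side product A ahead.

    substrate ⇌ intermediate A (K = 0.200, k = 0.00252 s⁻¹)
    substrate → intermediate B (k = 0.00285 s⁻¹)
    intermediate A → target (k = 0.00377 s⁻¹)
    coupling partner + intermediate A ⇌ intermediate C (K = 0.880 L mol⁻¹, k = 0.0268 L mol⁻¹ s⁻¹)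
    coupling partner + intermediate B → side product A (k = 0.0110 L mol⁻¹ s⁻¹)
    substrate + intermediate C → side product B (k = 0.00133 L mol⁻¹ s⁻¹)

In the new flask at 3.76 min, intermediate A goes to target at 0.18 of the rate at which coupling partner takes it into intermediate C, that step's forward rate alone, since it also runs back. In the scheme, coupling partner stands on the branch to target as well as on the step from intermediate B to side product A.

With 0.280 equiv of coupling partner and the same substrate, s gives 1.14. That neighbour flask computes to 1.14 at 40 s and 1.65 at 40 min, where its coupling partner stands at 0% of its own charge and intermediate B at 54.9% of the substrate charged.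

Readings and results were generated by integration with constants of no real substance; the scatter is artificial.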